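(The data were computed from invented constants.)

Take the flask's starting material as an account and enter where each part of it goes, using the earlier runs below.

| setting | north-east | south | flask |
|---|---|---|---|
| starting material | 0.10 M | 0.20 M | 0.10 M |
| partner | 1.1 equiv | 1.1 equiv | 1.10 equiv |
| second substrate | 1 equiv | 1 equiv | 1.00 equiv |
| precatalyst | 1.1 mol% | 1.1 mol% | 1.1 mol% |
| temperature | 50 °C | 35 °C | 50 °C |
| remark | the very flask that is asked about, followed so far | run made earlier |  |
| time |  |  | 6.0 d |

| run | time / h | target / % |
|---|---|---|
| north-east | 6.00 | 4.7 |
| north-east | 15.0 | 15.4 |
| north-east | 30.0 | 27.2 |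
| north-east | 50.0 | 34.7 |
| north-east | 72.0 | 37.5 |
| north-east | 96.0 | 39.4 |
| south | 8.00 | 2.2 |
| south | 15.0 | 6.4 |
| south | 20.0 | 11.5 |
| south | 30.0 | 19.9 |
| south | 40.0 | 27.4 |

(standard deviation of a reading: 0.5 percentage points)

- dusk: change nothing and wait 3.0 d more
- summer: at 6.0 d add partner, 50.0% of the amount charged, then wait 3.0 d
- dawn: at 6.0 d raise the temperature by 25 K, then wait 3.0 d
- noon: at 6.0 d add precatalyst, 100% of the amount charged, then wait 3.0 d
- midnight: at 6.0 d take out 90% of the target then present, then wait 3.0 d

- target that was removed still counts
- the analysis behind the earlier runs scatters by 0.5 percentage points, standard deviation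
- additions bring no volume worth counting

* target, in percent of the starting material first charged, at 6.0 d
* the option that brings most further target ("none" if no option brings more than 2 percentage points) (dusk / summer / dawn / noon / midnight / none)
* target present, with what was taken out counted in, in percent of the starting material first charged, after noon
* target present, with what was taken out counted in, in percent of the starting material first charged, after midnight

In the north-east run, which is the flask itself followed so far, target rose 2.8 percentage points in the 22.0 h up to 72.0 h, then 1.9 points in the 24.0 h up to 96.0 h. From these two gains I read a fade constant of 0.0206 h⁻¹, the fractional fall of the rate per hour, which is a half-life of 33.6 h. Each gain carries about 0.71 points of scatter, so this is a rough reading.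

At 96.0 h the rate divided by that constant came to 3 points, and this I called the reserve, the target still to come from a given moment while the rate keeps fading alike. The reserve shrinks with the same constant, so by 6.0 d I had it down to 1.1 points.

My ledger for the flask, in percent of the starting material charged, then ran as follows, assuming that target is the one outlet. The ceiling, target at 96.0 h plus the reserve, stood at 42.4%. There was 39.4% of target at 96.0 h, 1.9 points more arriving by 6.0 d, 1.1 points arriving later, and 57.6% staying unreacted. So I committed to 41.3% at 6.0 d, and by this reckoning waiting brings less than the margin of 2 points.

The forecast gave 40.8% (39.8% to 42.5%), which lies 0.50 points below my figure. It chose noon, with 58% (50% to 67%) after it and 41.2% (40% to 46%) after midnight, calling the loss “most likely catalyst death, though this is not proven”.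

The flask gave 41.1% at 6.0 d, and noon was the best option, with 49.8% after it, which is where it parts from the forecast, and 41.6% after midnight.

    free catalyst → spent catalyst (k = 1.30 × 10⁻⁵ s⁻¹, Ea = 98.0 kJ mol⁻¹)
    precatalyst ⇌ free catalyst (K = 1.70, k = 2.10 × 10⁻⁵ s⁻¹, Ea = 104 kJ mol⁻¹, ΔH = −42.0 kJ mol⁻¹)
    second substrate + partner + free catalyst → free catalyst + second product (k = 0.100 M⁻² s⁻¹, Ea = 56.0 kJ mol⁻¹)
    starting material + partner + free catalyst → free catalyst + target (k = 0.110 M⁻² s⁻¹, Ea = 57.0 kJ mol⁻¹)
    (constants at 50 °C)

In the flask free catalyst has a half-life of 15 h by its passing into spent catalyst alone, shorter than the 70 h half-life of second substrate by its own step at 20.3 h. At 6.0 d the flask held 96.6% of the catalyst charged as spent catalyst, beside 59% of its starting material and 28% of its partner. For the same charge left until 2.5 d, the reserve gives 36.1%, and that flask held 36.4% of target.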